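Abbreviation: TBS = tert-butyldimethylsilyl. Core numbering throughout: 3,7-dioxabicyclo[3.3.0]octan-2-one, with the lactone ring C2–O3–C4–C5–C1 and the ether ring C1–C8–O7–C6–C5.

## Analysis of the target

The target 14 is a cis-fused 3,7-dioxabicyclo[3.3.0]octan-2-one in which a γ-lactone (C2, O3, C4, C5, C1) and a tetrahydrofuran (C1, C8, O7, C6, C5) share the C1–C5 bond. C4 carries the 4-hydroxy-3,5-dimethoxyphenyl (syringyl) ring and C8 the 3,4-dihydroxyphenyl (catechol) ring. There are four contiguous stereocentres, C1 (R), C4 (S), C5 (S) and C8 (S). Their hydrogen atoms all lie on the convex face, so both aryl groups are endo: the syringyl group is cis to C6 on the lactone ring and the catechol group is cis to C2 on the ether ring. This endo,endo arrangement is the crowded one that equilibration would not give, so both benzylic centres must be set kinetically and afterwards kept away from conditions that open benzylic C–O bonds. The sensitive groups are the three phenols (the catechol oxidises easily), the C4–O3 bond (a p-hydroxybenzylic ester that can ionise to a quinone methide under base or to a cation under acid), and the C8–O7 ether (benzylic and β to the lactone carbonyl, so open to elimination). The two aryl groups are different, so each must also be delivered to its own carbon. The strategy rests on the lactone ring: an aryl-bearing C4 cis to the one-carbon branch C6 on C5, with C1 still unsubstituted, is the pattern formed when the β-carbon of an enal (C2, C1, C5) adds as a homoenolate to an aryl aldehyde (C4) and the new alkoxide closes O3–C2.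

## Retrosynthetic reasoning

**14 from 13 (three O–Si bonds).** The phenols are carried as TBS ethers from the first step. These ethers tolerate the carbene/amidine medium, an amide base, weak acid and hydrogenation, and they come off without hydrogenolysis, which would threaten the benzylic C4–O3 and C8–O7 bonds. The forward step must cleave three aryl silyl ethers without ever producing free phenoxide.

**13 from 12 (C1–H and C8–H).** Removing these two hydrogens gives the C1=C8 enol ether 12. C8 needs the less stable endo configuration, and addition of hydrogen is the one operation that sets it kinetically. The convex face of the folded bicycle is open, and the concave face is additionally covered by the syringyl group on C4. C1 can only become cis-fused. The forward step must saturate a tetrasubstituted alkene and leave two electron-rich arenes and the benzylic C–O bonds alone.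

**12 from 9, through 10 and 11 (O7–C8).** Cutting the enol ether C–O bond turns C8 into a ketone carbon and O7 into a primary alcohol. The reverse closure of a hydroxy ketone to a five-membered hemiketal, followed by dehydration to an enol ether conjugated with the lactone carbonyl, is close to automatic. The forward step has to free the primary silyl ether in 9 in the presence of three aryl silyl ethers, for which weak acid is the selective reagent.

**9 from 5 and 8 (C1–C8).** The ketone carbon C8 is disconnected from C1 as an acyl donor. Lactone 5 has a single enolisable position, so a Claisen-type acylation can only occur at C1. The catechol ring arrives as acid chloride 8, which fixes its place at C8. Compound 8 goes back through silyl ester 7 to acid 6.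

**5 from 2 and 4 (C4–C5 and O3–C2, the key disconnection).** Cutting the lactone at these two bonds gives two aldehydes. Enal 4 supplies C2, C1, C5 and C6 and reacts through its β-carbon with inverted polarity. Aldehyde 2 supplies C4 and the syringyl ring. A chiral carbene catalyst makes both bonds, the ring and both stereocentres in one operation, and the cis relation between aryl and C6 is the normal outcome of this annulation. No other disconnection of the lactone reaches such simple fragments.

**2 from 1, and 4 from 3.** Aldehyde 2 is the silyl ether of 1. Enal 4 is the two-carbon Wittig homologue of aldehyde 3, which fixes the (E) geometry.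

## Alternatives that were turned down

**Alternative 1: photocycloaddition of an aryl aldehyde to a chiral 3-furoate.**
- Disconnection: C4–C5, with a temporary O3–C6 bond. The furoate supplies C1, C2, C5, C6, C8 and O7.
- Forward key step: irradiation of acetylated syringaldehyde A1 with the appropriate enantiomer of the 8-phenylmenthyl furoate A2 adds the carbonyl group across the unsubstituted furan double bond and gives the exo-aryl oxetane A3.
- For it: the exo preference of furan–aryl aldehyde photocycloadditions translates, once O3–C6 is cleaved, into exactly the cis relation between the C4 aryl and C6. On relative configuration it is probably more dependable than the cis preference of the carbene annulation.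
- Against it: alkoxy-rich benzaldehydes have low-lying π,π* triplet states and add sluggishly. The auxiliary sits on the ester at the far double bond, so facial control over the reacting double bond should be weak. A3 still lacks the catechol ring. After the photoreaction the sequence needs selective reductive cleavage of the acetal bond O3–C6, lactonisation with removal of the auxiliary, an arylation at C8 of a β-alkoxyacrylate, hydrogenation and deprotection.
- Comparison: the chosen route brings the catechol ring in as acid chloride 8 and reaches the enol ether 12 in two steps from the lactone. It gives up some certainty in cis selectivity and gains a shorter, catalytic sequence without a stoichiometric auxiliary.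

**Alternative 2: oxidative radical cascade of a propargyl aroylacetate.**
- Disconnection: C1–C5 and O7–C6. All stereochemistry is reduced to C4, carried by the propargylic ester A4.
- Forward key step: Mn(OAc)3 (trivalent manganese) with Cu(OAc)2 (divalent copper) oxidises A4 to the C1 radical. This cyclises 5-exo-dig onto the alkyne, the vinyl radical at C6 is captured by the ketone oxygen, and oxidation gives the furan-fused lactone A5.
- For it: it is very convergent. Its only asymmetric task is a propargylic carbinol centre, which is easier to secure than the enantioselectivity of the carbene step, so it is stronger on absolute control. Hydrogenation of A5 from the face away from the syringyl group would set C1, C5 and C8 together in the required sense.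
- Against it: radical cyclisation through an ester tether is slow because the ester prefers the conformation that holds radical and alkyne apart. The hot acidic oxidising medium endangers a C4–O bond that is both benzylic and propargylic. Above all, A5 is an aromatic furan. Saturating it needs forcing hydrogenation, under which two electron-rich benzene rings and the C4–O3 bond (benzylic and furfurylic in A5) are at risk.
- Comparison: the chosen route has to reduce only one non-aromatic push–pull double bond. It offers a mild, well-defined last C–H bond-forming step in exchange for a weaker handle on absolute configuration.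

**Alternative 3: anionic cascade of an epoxy alkoxide with an aryl ynoate.**
- Disconnection: O7–C8, C1–C5 and O3–C2 in one operation. C4 and C5 come from the epoxy alcohol A6 and C8, C1, C2 from the ynoate A7.
- Forward key step: NaH in THF forms the alkoxide of A6, which adds to A7. The allenolate carbon C1 opens the epoxide at C5 with inversion, and the liberated C4 alkoxide attacks the ester to give the enol ether lactone A8.
- For it: both rings and three bonds form in one flask. The stereocentres of A6 come from an asymmetric epoxidation of predictable sense and high selectivity, so it is clearly stronger than the chosen route on enantiocontrol. A8 is the benzyl-protected counterpart of 12.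
- Against it: the cascade requires a short-lived vinyl anion to open the epoxide at C5 through a planar, strained tether, while the electronically preferred site of this electron-rich aryl epoxide is the benzylic C4. Payne rearrangement of the epoxy alkoxide and simple protonation to an open-chain β-alkoxyacrylate compete. The aryl epoxide is acid-labile. The benzyl ethers must later be removed by hydrogenolysis from a molecule with two benzylic C–O bonds of its own.
- Comparison: the chosen route reaches the same kind of enol ether by separately known steps and ends with fluoride instead of hydrogenolysis. It offers lower mechanistic risk after the key step in exchange for less secure enantioselectivity.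

Key step: step 3

Assumption: the enantiomer of the aminoindanol-derived triazolium salt that gives the (4S,5S) lactone 5 is fixed in a first screen with this substrate pair, and the route is written for it.

## Route

Step 1
Reactants: 1 syringaldehyde (4-hydroxy-3,5-dimethoxybenzaldehyde)
Product: 2 4-(tert-butyldimethylsilyloxy)-3,5-dimethoxybenzaldehyde
Conditions: TBSCl (1.3 equiv), imidazole (2.5 equiv), DMF, rt
Reagents that add atoms: tert-butyldimethylsilyl chloride, CC(C)(C)[Si](C)(C)Cl
Why: Standard silylation of a phenol with a silyl chloride and imidazole; the hydroxyl is flanked by two methoxy groups but is acidic (para formyl group) and should silylate cleanly in DMF.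

Step 2
Reactants: 3 (tert-butyldimethylsilyloxy)acetaldehyde
Product: 4 (E)-4-(tert-butyldimethylsilyloxy)but-2-enal
Conditions: Ph3P=CHCHO (1.05 equiv), toluene, 80 °C
Reagents that add atoms: (triphenylphosphoranylidene)acetaldehyde, O=CC=P(c1ccccc1)(c1ccccc1)c1ccccc1
Why: Wittig olefination with a formyl-stabilised ylide, which should give the (E)-enal; near-stoichiometric ylide limits a second homologation because the product enal is less electrophilic than the α-silyloxy aldehyde 3.

Step 3
Reactants: 2 4-(tert-butyldimethylsilyloxy)-3,5-dimethoxybenzaldehyde, 4 (E)-4-(tert-butyldimethylsilyloxy)but-2-enal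
Product: 5 (4S,5S)-4-[(tert-butyldimethylsilyloxy)methyl]-5-[4-(tert-butyldimethylsilyloxy)-3,5-dimethoxyphenyl]oxolan-2-one (aryl and silyloxymethyl cis)
Conditions: cis-2-mesityl-5a,10b-dihydro-4H,6H-indeno[2,1-b][1,2,4]triazolo[4,3-d][1,4]oxazin-2-ium tetrafluoroborate (10 mol %; enantiomer chosen for the (4S,5S) lactone), 1,8-diazabicyclo[5.4.0]undec-7-ene (15 mol %), THF, 4 Å MS, rt; enal added by syringe pump over 8 h to the aldehyde, which is taken in 1.5-fold excess
Reagents that add atoms: none
Why: The carbene generated from the triazolium salt adds to the formyl group of 4, and proton transfer gives the extended Breslow intermediate, whose β-carbon (future C5) is nucleophilic, a homoenolate equivalent. This carbon adds to the aldehyde carbon of 2 (C4–C5), and tautomerisation of the enol gives an acyl azolium that carries the new alkoxide. The alkoxide attacks the acyl azolium carbonyl in a 5-exo-trig closure (O3–C2), which forms the lactone ring and turns the catalyst over, so the step is a one-to-one union in which every atom of 2 and 4 ends up in 5. The closest known reaction type is the carbene-catalysed annulation of enals with aromatic aldehydes to cis-4,5-disubstituted γ-butyrolactones. C5 is set by the catalyst, whose indane backbone and N-mesityl group leave one face of the planar homoenolate open. C4 is set relative to C5 by a compact transition state in which the aldehyde oxygen lies near the enol hydroxyl and the aryl group points away from the azolium, which places aryl and silyloxymethyl on the same side of the new ring. The step needs cross-coupling over enal self-coupling and retention of the γ-oxygen: 2 cannot form a homoenolate, keeping 4 at low concentration against a surplus of 2 stops the enal from serving as its own electrophile, the silyloxy group twisted out of conjugation between two methoxy groups leaves the formyl group of 2 reasonably electrophilic, and silyloxide is too poor a leaving group for γ-elimination to compete. Unreacted 2 and the trans diastereomer are to be removed by chromatography and the enantiomeric purity raised by recrystallisation if the lactone is crystalline.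

Step 4
Reactants: 6 3,4-dihydroxybenzoic acid
Product: 7 tert-butyldimethylsilyl 3,4-bis(tert-butyldimethylsilyloxy)benzoate
Conditions: TBSCl (3.3 equiv), imidazole (7 equiv), DMF, rt
Reagents that add atoms: tert-butyldimethylsilyl chloride, CC(C)(C)[Si](C)(C)Cl
Why: Exhaustive silylation of both phenols and the carboxylic acid under standard silyl chloride/imidazole conditions.

Step 5
Reactants: 7 tert-butyldimethylsilyl 3,4-bis(tert-butyldimethylsilyloxy)benzoate
Product: 8 3,4-bis(tert-butyldimethylsilyloxy)benzoyl chloride
Conditions: (COCl)2 (1.2 equiv), N,N-dimethylformamide (cat.), CH2Cl2, 0 °C to rt; evaporate, use crude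
Reagents that add atoms: oxalyl chloride, ClC(=O)C(Cl)=O
Why: Silyl esters are converted directly into acid chlorides by the chloroiminium salt formed from oxalyl chloride and the formamide, with the silyl group leaving as its chloride; no free HCl is involved, so the aryl silyl ethers should survive.

Step 6
Reactants: 5 cis lactone, 8 3,4-bis(tert-butyldimethylsilyloxy)benzoyl chloride
Product: 9 (3S,4S,5S)-3-[3,4-bis(tert-butyldimethylsilyloxy)benzoyl]-4-[(tert-butyldimethylsilyloxy)methyl]-5-[4-(tert-butyldimethylsilyloxy)-3,5-dimethoxyphenyl]oxolan-2-one (aroyl trans to silyloxymethyl; C3 labile)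
Conditions: LiN(SiMe3)2 (2.2 equiv), THF, −78 °C; then 8 (1.1 equiv), −78 to −40 °C; aq NH4Cl
Reagents that add atoms: none
Why: Claisen-type C-acylation of a lithium lactone enolate with an aroyl chloride; the second equivalent of base deprotonates the more acidic β-keto lactone as it forms, which prevents proton transfer to unreacted enolate and double acylation. C1 (oxolane C3) is set trans but is enolisable, and its configuration is irrelevant because it becomes sp2 in the next step.

Step 7
Reactants: 9 β-keto lactone
Product: 12 (4S,5S)-8-[3,4-bis(tert-butyldimethylsilyloxy)phenyl]-4-[4-(tert-butyldimethylsilyloxy)-3,5-dimethoxyphenyl]-3,7-dioxabicyclo[3.3.0]oct-1(8)-en-2-one, via hydroxy keto lactone 10 (not isolated), via cyclic hemiketal 11 (not isolated)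
Conditions: AcOH/THF/H2O (3:1:1), rt; evaporate with toluene; then pyridinium p-toluenesulfonate (0.1 equiv), toluene, 4 Å MS, 60 °C
Reagents that add atoms: none
Why: Weak aqueous acid cleaves a primary alkyl silyl ether much faster than aryl silyl ethers; the freed C6 hydroxyl adds to the aryl ketone (5-exo-trig, after epimerisation of C1 through the enol) and the hemiketal is dehydrated under mild acid catalysis to the enol ether conjugated with the lactone carbonyl. C4 and C5 are not involved, and the acid is kept weak so that the benzylic C4–O3 bond does not ionise.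

Step 8
Reactants: 12 bicyclic enol ether lactone
Product: 13 (1R,4S,5S,8S)-8-[3,4-bis(tert-butyldimethylsilyloxy)phenyl]-4-[4-(tert-butyldimethylsilyloxy)-3,5-dimethoxyphenyl]-3,7-dioxabicyclo[3.3.0]octan-2-one
Conditions: H2 (3 atm), Rh on Al2O3 (5 wt % Rh), EtOAc, rt
Reagents that add atoms: none
Why: Heterogeneous syn hydrogenation of a β-alkoxyacrylate-type double bond; rhodium on alumina is the usual choice for such enol ethers because it adds hydrogen with little cleavage of benzylic C–O bonds. Both hydrogens should arrive on the convex face that carries H5 and H4, since the concave face is blocked by the fold of the bicycle and by the syringyl group; this gives the cis ring fusion (C1, R) and the endo catechol ring (C8, S).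

Step 9
Reactants: 13 tris-silyl ether of the target
Product: 14 (1R,4S,5S,8S)-8-(3,4-dihydroxyphenyl)-4-(4-hydroxy-3,5-dimethoxyphenyl)-3,7-dioxabicyclo[3.3.0]octan-2-one (target)
Conditions: Bu4NF (3.6 equiv), AcOH (3.6 equiv), THF, 0 °C, argon
Reagents that add atoms: none
Why: Fluoride cleavage of aryl silyl ethers; acetic acid keeps the liberated phenols protonated, so no phenoxide is available to expel the C4 carboxylate or the C8 alkoxide, and argon protects the catechol. No stereocentre is touched.

## Compound list

1 | syringaldehyde (4-hydroxy-3,5-dimethoxybenzaldehyde) | COc1cc(C=O)cc(OC)c1O | starting material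
2 | 4-(tert-butyldimethylsilyloxy)-3,5-dimethoxybenzaldehyde | COc1cc(C=O)cc(OC)c1O[Si](C)(C)C(C)(C)C | intermediate
3 | (tert-butyldimethylsilyloxy)acetaldehyde | O=CCO[Si](C)(C)C(C)(C)C | starting material
4 | (E)-4-(tert-butyldimethylsilyloxy)but-2-enal | O=C/C=C/CO[Si](C)(C)C(C)(C)C | intermediate
5 | (4S,5S)-4-[(tert-butyldimethylsilyloxy)methyl]-5-[4-(tert-butyldimethylsilyloxy)-3,5-dimethoxyphenyl]oxolan-2-one | COc1cc([C@H]2OC(=O)C[C@H]2CO[Si](C)(C)C(C)(C)C)cc(OC)c1O[Si](C)(C)C(C)(C)C | intermediate
6 | 3,4-dihydroxybenzoic acid | OC(=O)c1ccc(O)c(O)c1 | starting material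
7 | tert-butyldimethylsilyl 3,4-bis(tert-butyldimethylsilyloxy)benzoate | CC(C)(C)[Si](C)(C)OC(=O)c1ccc(O[Si](C)(C)C(C)(C)C)c(O[Si](C)(C)C(C)(C)C)c1 | intermediate
8 | 3,4-bis(tert-butyldimethylsilyloxy)benzoyl chloride | ClC(=O)c1ccc(O[Si](C)(C)C(C)(C)C)c(O[Si](C)(C)C(C)(C)C)c1 | intermediate
9 | (3S,4S,5S)-3-[3,4-bis(tert-butyldimethylsilyloxy)benzoyl]-4-[(tert-butyldimethylsilyloxy)methyl]-5-[4-(tert-butyldimethylsilyloxy)-3,5-dimethoxyphenyl]oxolan-2-one | COc1cc([C@H]2OC(=O)[C@H](C(=O)c3ccc(O[Si](C)(C)C(C)(C)C)c(O[Si](C)(C)C(C)(C)C)c3)[C@H]2CO[Si](C)(C)C(C)(C)C)cc(OC)c1O[Si](C)(C)C(C)(C)C | intermediate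
10 | (3S,4S,5S)-3-[3,4-bis(tert-butyldimethylsilyloxy)benzoyl]-4-(hydroxymethyl)-5-[4-(tert-butyldimethylsilyloxy)-3,5-dimethoxyphenyl]oxolan-2-one (C3 equilibrates through the enol) | COc1cc([C@H]2OC(=O)[C@H](C(=O)c3ccc(O[Si](C)(C)C(C)(C)C)c(O[Si](C)(C)C(C)(C)C)c3)[C@H]2CO)cc(OC)c1O[Si](C)(C)C(C)(C)C | intermediate (not isolated)
11 | (1R,4S,5S)-8-[3,4-bis(tert-butyldimethylsilyloxy)phenyl]-8-hydroxy-4-[4-(tert-butyldimethylsilyloxy)-3,5-dimethoxyphenyl]-3,7-dioxabicyclo[3.3.0]octan-2-one (both C8 anomers) | COc1cc([C@H]2OC(=O)[C@@H]3[C@H]2COC3(O)c2ccc(O[Si](C)(C)C(C)(C)C)c(O[Si](C)(C)C(C)(C)C)c2)cc(OC)c1O[Si](C)(C)C(C)(C)C | intermediate (not isolated)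
12 | (4S,5S)-8-[3,4-bis(tert-butyldimethylsilyloxy)phenyl]-4-[4-(tert-butyldimethylsilyloxy)-3,5-dimethoxyphenyl]-3,7-dioxabicyclo[3.3.0]oct-1(8)-en-2-one | COc1cc([C@H]2OC(=O)C3=C(c4ccc(O[Si](C)(C)C(C)(C)C)c(O[Si](C)(C)C(C)(C)C)c4)OC[C@@H]23)cc(OC)c1O[Si](C)(C)C(C)(C)C | intermediate
13 | (1R,4S,5S,8S)-8-[3,4-bis(tert-butyldimethylsilyloxy)phenyl]-4-[4-(tert-butyldimethylsilyloxy)-3,5-dimethoxyphenyl]-3,7-dioxabicyclo[3.3.0]octan-2-one | COc1cc([C@H]2OC(=O)[C@@H]3[C@H]2CO[C@@H]3c2ccc(O[Si](C)(C)C(C)(C)C)c(O[Si](C)(C)C(C)(C)C)c2)cc(OC)c1O[Si](C)(C)C(C)(C)C | intermediate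
14 | (1R,4S,5S,8S)-8-(3,4-dihydroxyphenyl)-4-(4-hydroxy-3,5-dimethoxyphenyl)-3,7-dioxabicyclo[3.3.0]octan-2-one | COc1cc([C@H]2OC(=O)[C@@H]3[C@H]2CO[C@@H]3c2ccc(O)c(O)c2)cc(OC)c1O | target

## Step count and uncertain steps

Total: 9 steps. Longest linear sequence: 6 steps (1, 3, 6, 7, 8, 9 from syringaldehyde 1; the branches from 3 and from 6 are equally long).

**Step 3 (key step).**
What may go wrong: self-coupling of the enal, in which the homoenolate adds to a second molecule of 4; slow addition to 2, whose formyl group is only moderately electrophilic; base-induced dienolisation of 4 or expulsion of silyloxide from the γ-carbon; insufficient cis or facial selectivity, because high enantioselectivity with an aliphatic enal and an electron-rich aryl aldehyde is not assured.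
Fallback, from 2 back to 5, by an auxiliary-controlled anti-aldol reaction: (S)-4-benzyl-3-(pent-4-enoyl)oxazolidin-2-one F1 is made by N-acylation of the parent oxazolidinone and combined with 2 under MgCl2 catalysis (MgCl2 20 mol %, Et3N, Me3SiCl, EtOAc, rt). The chelated (Z)-magnesium enolate is attacked on the face away from the benzyl group and in the anti sense, which should give the silylated anti-aldol adduct F2. Brief treatment with 1 M HCl in THF frees the anti-aldol alcohol F3, and LiBH4 (THF, trace water, 0 °C) removes the auxiliary reductively to give the 2-allyl-1-arylpropane-1,3-diol F4. TBSCl and imidazole at 0 °C silylate only the primary hydroxyl, giving the homoallylic alcohol F5. OsO4 (cat.), NaIO4 and 2,6-lutidine in dioxane/water cleave the terminal alkene, and the aldehyde closes onto the benzylic hydroxyl to the lactol F6, which PhI(OAc)2 with catalytic 2,2,6,6-tetramethylpiperidin-1-oxyl oxidises to lactone 5. The anti relation of the aldol adduct becomes the cis relation of aryl and silyloxymethyl in the ring.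

**Step 6 (aroylation).**
What may go wrong: O-acylation of the enolate to an enol ester, consumption of the acid chloride by the excess amide base, or quenching of the enolate by the product.
Fallback, from 5 back to 9, by aldol addition and oxidation: the lithium enolate of 5 (LiN(SiMe3)2, THF, −78 °C) is added to 3,4-bis(tert-butyldimethylsilyloxy)benzaldehyde F7, made by silylating 3,4-dihydroxybenzaldehyde. A cold quench gives the β-hydroxy lactone F8 as carbinol epimers, and Dess–Martin periodinane (NaHCO3, CH2Cl2) oxidises it to 9.

**Step 7 (desilylation and cyclodehydration).**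
What may go wrong: migration of the lactone acyl group to the freed C6 hydroxyl, followed by closure of the benzylic hydroxyl onto the ketone, which would give a constitutionally isomeric bicycle; epimerisation at C4 through benzylic ionisation if the acid is too strong; incomplete dehydration of the hemiketal.
Fallback, from 5 back to 12, which removes the primary silyl group before any ketone is present and makes the C1–C8 bond intramolecularly: AcOH/THF/H2O converts 5 into the hydroxymethyl lactone F9, and esterification with 8 (pyridine, catalytic 4-(dimethylamino)pyridine, CH2Cl2, 0 °C) gives the C6 aroyl ester F10. LiN(SiMe3)2 (2.2 equiv, THF, −78 to 0 °C) forms the C1 enolate, which attacks the ester carbonyl through a five-membered transition state (O-to-C aroyl shift). The quench delivers 10 in equilibrium with 11, which is dehydrated as in step 7 (pyridinium p-toluenesulfonate, toluene, 4 Å MS) to 12.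

**Step 8 (hydrogenation).**
What may go wrong: no reaction at the tetrasubstituted, electron-rich double bond under mild pressure; under more forcing conditions, saturation of the alkoxy-substituted benzene rings or hydrogenolysis of the benzylic C4–O3 bond.
Fallback, from 12 back to 13, by dissolving-metal-type conjugate reduction: SmI2 (divalent samarium, 3 equiv) in THF/MeOH at −78 to 0 °C transfers two electrons to the β-aryl enoate. Protonation at C8 should occur on the open convex face, and protonation of the samarium enolate at C1 can only give the cis-fused lactone. No new compound is isolated.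

**Step 9 (global desilylation).**
What may go wrong: phenoxide formation if the medium becomes basic, followed by opening of the C4–O3 bond to a quinone methide with re-closure to the exo epimer; epimerisation or β-elimination at C8; air oxidation of the catechol.
Fallback, from 12 back to 14, by changing the order of the last two operations: the three silyl groups are removed at the enol ether stage, where C8 is sp2 and cannot epimerise or eliminate (Bu4NF/AcOH, THF, 0 °C), giving the triphenolic enol ether F11. F11 is then hydrogenated under the conditions of step 8, so the last step is a neutral hydrogenation that gives 14 directly.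

## Further compounds

F1 | step 3 | (S)-4-benzyl-3-(pent-4-enoyl)oxazolidin-2-one | C=CCCC(=O)N1[C@@H](Cc2ccccc2)COC1=O
F2 | step 3 | (S)-4-benzyl-3-{(2R)-2-[(S)-[4-(tert-butyldimethylsilyloxy)-3,5-dimethoxyphenyl](trimethylsilyloxy)methyl]pent-4-enoyl}oxazolidin-2-one | COc1cc([C@@H](O[Si](C)(C)C)[C@@H](CC=C)C(=O)N2[C@@H](Cc3ccccc3)COC2=O)cc(OC)c1O[Si](C)(C)C(C)(C)C
F3 | step 3 | (S)-4-benzyl-3-{(2R)-2-[(S)-[4-(tert-butyldimethylsilyloxy)-3,5-dimethoxyphenyl](hydroxy)methyl]pent-4-enoyl}oxazolidin-2-one | COc1cc([C@@H](O)[C@@H](CC=C)C(=O)N2[C@@H](Cc3ccccc3)COC2=O)cc(OC)c1O[Si](C)(C)C(C)(C)C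
F4 | step 3 | (1S,2S)-2-allyl-1-[4-(tert-butyldimethylsilyloxy)-3,5-dimethoxyphenyl]propane-1,3-diol | COc1cc([C@@H](O)[C@@H](CC=C)CO)cc(OC)c1O[Si](C)(C)C(C)(C)C
F5 | step 3 | (1S,2S)-2-[(tert-butyldimethylsilyloxy)methyl]-1-[4-(tert-butyldimethylsilyloxy)-3,5-dimethoxyphenyl]pent-4-en-1-ol | COc1cc([C@@H](O)[C@@H](CC=C)CO[Si](C)(C)C(C)(C)C)cc(OC)c1O[Si](C)(C)C(C)(C)C
F6 | step 3 | (4S,5S)-4-[(tert-butyldimethylsilyloxy)methyl]-5-[4-(tert-butyldimethylsilyloxy)-3,5-dimethoxyphenyl]oxolan-2-ol (both anomers) | COc1cc([C@H]2OC(O)C[C@H]2CO[Si](C)(C)C(C)(C)C)cc(OC)c1O[Si](C)(C)C(C)(C)C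
F7 | step 6 | 3,4-bis(tert-butyldimethylsilyloxy)benzaldehyde | O=Cc1ccc(O[Si](C)(C)C(C)(C)C)c(O[Si](C)(C)C(C)(C)C)c1
F8 | step 6 | (3S,4S,5S)-3-{[3,4-bis(tert-butyldimethylsilyloxy)phenyl](hydroxy)methyl}-4-[(tert-butyldimethylsilyloxy)methyl]-5-[4-(tert-butyldimethylsilyloxy)-3,5-dimethoxyphenyl]oxolan-2-one (carbinol epimers) | COc1cc([C@H]2OC(=O)[C@H](C(O)c3ccc(O[Si](C)(C)C(C)(C)C)c(O[Si](C)(C)C(C)(C)C)c3)[C@H]2CO[Si](C)(C)C(C)(C)C)cc(OC)c1O[Si](C)(C)C(C)(C)C
F9 | step 7 | (4S,5S)-4-(hydroxymethyl)-5-[4-(tert-butyldimethylsilyloxy)-3,5-dimethoxyphenyl]oxolan-2-one | COc1cc([C@H]2OC(=O)C[C@H]2CO)cc(OC)c1O[Si](C)(C)C(C)(C)C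
F10 | step 7 | {(2S,3S)-2-[4-(tert-butyldimethylsilyloxy)-3,5-dimethoxyphenyl]-5-oxooxolan-3-yl}methyl 3,4-bis(tert-butyldimethylsilyloxy)benzoate | COc1cc([C@H]2OC(=O)C[C@H]2COC(=O)c2ccc(O[Si](C)(C)C(C)(C)C)c(O[Si](C)(C)C(C)(C)C)c2)cc(OC)c1O[Si](C)(C)C(C)(C)C
F0 | step 8 | none | none
F11 | step 9 | (4S,5S)-8-(3,4-dihydroxyphenyl)-4-(4-hydroxy-3,5-dimethoxyphenyl)-3,7-dioxabicyclo[3.3.0]oct-1(8)-en-2-one | COc1cc([C@H]2OC(=O)C3=C(c4ccc(O)c(O)c4)OC[C@@H]23)cc(OC)c1O
A1 | alternative 1 | 4-acetoxy-3,5-dimethoxybenzaldehyde | COc1cc(C=O)cc(OC)c1OC(C)=O
A2 | alternative 1 | 8-phenylmenthyl furan-3-carboxylate (one enantiomer; auxiliary stereocentres left unspecified in the SMILES of A2 and A3) | CC1CCC(C(C1)OC(=O)c1ccoc1)C(C)(C)c1ccccc1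
A3 | alternative 1 | 8-phenylmenthyl exo-6-(4-acetoxy-3,5-dimethoxyphenyl)-2,7-dioxabicyclo[3.2.0]hept-3-ene-4-carboxylate | CC1CCC(C(C1)OC(=O)C1=CO[C@H]2O[C@H](c3cc(OC)c(OC(C)=O)c(OC)c3)[C@@H]12)C(C)(C)c1ccccc1
A4 | alternative 2 | (S)-1-(4-acetoxy-3,5-dimethoxyphenyl)prop-2-yn-1-yl 3-(3,4-diacetoxyphenyl)-3-oxopropanoate | COc1cc([C@H](C#C)OC(=O)CC(=O)c2ccc(OC(C)=O)c(OC(C)=O)c2)cc(OC)c1OC(C)=O
A5 | alternative 2 | (3R)-3-(4-acetoxy-3,5-dimethoxyphenyl)-6-(3,4-diacetoxyphenyl)-1H,3H-furo[3,4-c]furan-1-one | COc1cc([C@H]2OC(=O)c3c2coc3-c2ccc(OC(C)=O)c(OC(C)=O)c2)cc(OC)c1OC(C)=O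
A6 | alternative 3 | [(2R,3R)-3-(4-benzyloxy-3,5-dimethoxyphenyl)oxiran-2-yl]methanol | OC[C@H]1O[C@@H]1c1cc(OC)c(OCc2ccccc2)c(OC)c1
A7 | alternative 3 | methyl 3-[3,4-bis(benzyloxy)phenyl]prop-2-ynoate | COC(=O)C#Cc1ccc(OCc2ccccc2)c(OCc2ccccc2)c1
A8 | alternative 3 | (4S,5S)-8-[3,4-bis(benzyloxy)phenyl]-4-(4-benzyloxy-3,5-dimethoxyphenyl)-3,7-dioxabicyclo[3.3.0]oct-1(8)-en-2-one | COc1cc([C@H]2OC(=O)C3=C(c4ccc(OCc5ccccc5)c(OCc5ccccc5)c4)OC[C@@H]23)cc(OC)c1OCc1ccccc1
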